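**Retrosynthetic overview**

- Feature: C3 is the oxygen-bearing alkene carbon of the 3(2H)-furanone (ring C: O, C3, C2, C1, C10). It is a carbonyl-level carbon between C2 and the vinyl carbon C4 on the ten-membered carbocycle (ring B: C1–C10), so this single atom can be supplied as CO.
- Endgame: the C11=C13 methylene comes from the C13 dimethylamine adduct (MeI, base). The C6 angelate comes from the C6 silyl ether. Ring C comes from the 10-hydroxy-1-yn-3-one 27 (Et2NH, then aqueous acid).
- Key disconnection: C2–C3 and C3–C4 of 27 lead back to the open-chain Z vinyl iodide/terminal alkyne 25 and CO 26 (carbonylative Sonogashira ring closure).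
- 25 comes from trans lactone acid 16, whose carboxyl carbon is C6 (ynone, Z β-iodoenone, carbinol); C13 enters by a Mannich reaction. 16 comes from an Evans syn aldol (C7–C8) of succinyl imide 11 with aldehyde 8, which is made from (R)-citramalic acid (C1, C8–C10, C14).
- Ring order: lactone ring A (step 8), carbocycle ring B (step 16), furanone ring C (step 17).

Key step: step 16

Remark on numbering: germacrane numbering is used. C1 is the ketone; C2=C3 is the furanone alkene, with the ring oxygen on C3 and C10; C4 carries methyl C15 and is double-bonded to C5. C6 carries the angelate, C7 follows, C8 carries the lactone oxygen, C9 follows, C10 carries methyl C14, and C11–C13 are the methylene lactone.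

Remark on descriptors: the CIP letters at C6 and C7 switch along the route only because substituent ranks change (iodine on C4; H, Si or C on O6). The spatial arrangement stays the same.

Assumption: compounds 1, 9, 10, 17, 26 and 31 are taken as commercial.

**Step 1**
Reactants: 1 (R)-citramalic acid
Product: 2 2-[(4R)-2,2,4-trimethyl-5-oxo-1,3-dioxolan-4-yl]acetic acid
Conditions: Me2C(OMe)2, p-TsOH·H2O (cat.), CH2Cl2, rt
Reagents that add atoms: 2,2-dimethoxypropane, COC(C)(C)OC
Why: Acid-catalysed acetonide (dioxolanone) formation ties the tertiary hydroxyl and the adjacent C1 carboxyl into a five-membered ring, which tells the two carboxyl groups apart and leaves the chiral-pool centre C10 untouched.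

**Step 2**
Reactants: 2 dioxolanone acid
Product: 4 (3R)-3-hydroxy-3-methyloxolan-2-one, via hydroxyethyl dioxolanone 3 (not isolated)
Conditions: BH3·SMe2, THF, 0 °C to rt; MeOH quench; then p-TsOH·H2O (cat.), CH2Cl2, rt
Reagents that add atoms: none
Why: Chemoselective borane reduction of the free carboxylic acid (C8) beside the dioxolanone is followed by acid-catalysed translactonisation, in which the new primary alcohol takes over the C1 acyl group and acetone leaves.

**Step 3**
Reactants: 4 hydroxy lactone
Product: 5 (3R)-3-methyl-3-(triethylsilyloxy)oxolan-2-one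
Conditions: TESOTf, 2,6-lutidine, CH2Cl2, 0 °C
Reagents that add atoms: triethylsilyl trifluoromethanesulfonate, CC[Si](CC)(CC)OS(=O)(=O)C(F)(F)F
Why: Silyl triflate silylation is the standard way to cap a hindered tertiary alcohol, and the TES group can later be removed in the presence of a TBS ether.

**Step 4**
Reactants: 5 silyloxy lactone
Product: 6 (3R)-3-methyl-3-(triethylsilyloxy)oxolan-2-ol (anomer mixture)
Conditions: iBu2AlH (1.1 equiv), CH2Cl2, −78 °C; aq. potassium sodium tartrate
Reagents that add atoms: none
Why: Partial lactone reduction stops at the lactol because the tetrahedral aluminium alkoxide is stable at −78 °C.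

**Step 5**
Reactants: 6 lactol
Product: 7 (3R)-3-methyl-3-(triethylsilyloxy)pent-4-yn-1-ol
Conditions: dimethyl (1-diazo-2-oxopropyl)phosphonate, K2CO3, MeOH, 0 °C to rt
Reagents that add atoms: dimethyl (1-diazo-2-oxopropyl)phosphonate, CC(=O)C(=[N+]=[N-])P(=O)(OC)OC
Why: Ohira–Bestmann (Seyferth–Gilbert) homologation acts on the hydroxy aldehyde in equilibrium with the lactol and adds C2; the aldehyde has no α-hydrogen, so C10 cannot epimerise, and the C8 alcohol is released at the same time.

**Step 6**
Reactants: 7 alkynol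
Product: 8 (3R)-3-methyl-3-(triethylsilyloxy)pent-4-ynal
Conditions: 2,2,6,6-tetramethylpiperidin-1-oxyl (TEMPO, cat.), PhI(OAc)2, CH2Cl2, rt
Reagents that add atoms: none
Why: Oxoammonium (TEMPO/PhI(OAc)2) oxidation takes a primary alcohol to the aldehyde without base, so the β-silyloxy group should not be eliminated.

**Step 7**
Reactants: 9 (4R)-4-benzyl-1,3-oxazolidin-2-one; 10 methyl 4-chloro-4-oxobutanoate
Product: 11 methyl 4-[(4R)-4-benzyl-2-oxo-1,3-oxazolidin-3-yl]-4-oxobutanoate
Conditions: Et3N, 4-(dimethylamino)pyridine (cat.), CH2Cl2, 0 °C to rt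
Reagents that add atoms: none
Why: Catalysed N-acylation of the oxazolidinone with an acid chloride gives the imide that carries C6, C7, C11 and C12.

**Step 8**
Reactants: 11 succinyl imide; 8 aldehyde
Product: 14 (4R)-4-benzyl-3-{(2S,3R)-2-[(2R)-2-methyl-2-(triethylsilyloxy)but-3-yn-1-yl]-5-oxooxolane-3-carbonyl}-1,3-oxazolidin-2-one, via Z boron enolate 12 (not isolated), via syn aldol hydroxy ester 13 (not isolated)
Conditions: 11, Bu2BOTf, Et3N, CH2Cl2, 0 °C; 8, −78 to 0 °C; pH 7 buffer, MeOH, H2O2, 0 °C; then pyridinium p-toluenesulfonate (cat.), CH2Cl2, rt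
Reagents that add atoms: dibutylboryl trifluoromethanesulfonate, CCCCB(CCCC)OS(=O)(=O)C(F)(F)F (its boron group is held only in 12)
Why: In this Evans syn aldol the imide is enolised in preference to the ester, and 12 reacts through a chair Zimmerman–Traxler transition state on the face away from the benzyl group of the (R)-auxiliary, which sets C7 (R) and C8 (S) together regardless of the remote C10 centre; the γ-hydroxy ester 13 then lactonises to the trans-disubstituted ring A.

**Step 9**
Reactants: 14 lactone imide
Product: 16 (2S,3R)-2-[(2R)-2-methyl-2-(triethylsilyloxy)but-3-yn-1-yl]-5-oxooxolane-3-carboxylic acid, via peroxy acid 15 (not isolated)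
Conditions: LiOH, H2O2, THF–H2O, 0 °C; Na2SO3; cold 1 M HCl to pH 3
Reagents that add atoms: hydrogen peroxide (as LiOOH), OO
Why: Hydroperoxide cleavage of an N-acyloxazolidinone attacks the exocyclic imide carbonyl and sulfite reduces the peracid; C7 already sits in the thermodynamically preferred trans arrangement, so no epimer should build up, and any opened lactone recloses on acidification.

**Step 10**
Reactants: 16 lactone acid; 17 tributyl(prop-1-yn-1-yl)stannane
Product: 19 (4R,5S)-4-(but-2-ynoyl)-5-[(2R)-2-methyl-2-(triethylsilyloxy)but-3-yn-1-yl]oxolan-2-one, via acid chloride 18 (not isolated)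
Conditions: 1-chloro-N,N,2-trimethylprop-1-en-1-amine, CH2Cl2, 0 °C; then 17, Pd2(dba)3 (2.5 mol %), P(2-furyl)3 (10 mol %), toluene, rt to 40 °C
Reagents that add atoms: 1-chloro-N,N,2-trimethylprop-1-en-1-amine, CC(C)=C(Cl)N(C)C (its chlorine is held only in 18)
Why: Neutral acid chloride formation with Ghosez's reagent and a Stille acylation with an alkynylstannane add C5, C4 and C15 without base or copper, which spares the terminal alkyne, the silyl ether and the β-acyloxy ketone motif (C7–H, C8–O) that base would eliminate.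

**Step 11**
Reactants: 19 ynone
Product: 20 (4R,5S)-4-[(2Z)-3-iodobut-2-enoyl]-5-[(2R)-2-methyl-2-(triethylsilyloxy)but-3-yn-1-yl]oxolan-2-one
Conditions: NaI, AcOH (3 equiv), MeCN, rt
Reagents that add atoms: sodium iodide, [Na+].[I-]
Why: In this conjugate hydroiodination of an ynone, iodide adds to C4 and the allenol is protonated on the side away from iodine; the net anti addition gives the kinetic Z β-iodoenone, and the unactivated terminal alkyne does not react.

**Step 12**
Reactants: 20 Z β-iodoenone
Product: 21 (4S,5S)-4-[(1R,2Z)-1-hydroxy-3-iodobut-2-en-1-yl]-5-[(2R)-2-methyl-2-(triethylsilyloxy)but-3-yn-1-yl]oxolan-2-one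
Conditions: (S)-Me-CBS oxazaborolidine [(3aS)-1-methyl-3,3-diphenyltetrahydro-1H,3H-pyrrolo[1,2-c][1,3,2]oxazaborole, 20 mol %], catecholborane, toluene, −78 °C; pH 7 buffer
Reagents that add atoms: none
Why: In this Corey–Bakshi–Shibata reduction the iodoalkenyl arm, held s-cis with iodine next to the carbonyl oxygen, should act as the large group, so the (S)-catalyst should deliver hydride to give the 6R carbinol (same sense as acetophenone to (R)-1-phenylethanol); this is also the Felkin–Anh face (hydride anti to C8), and catecholborane at −78 °C leaves the lactone and the alkyne alone.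

**Step 13**
Reactants: 21 allylic alcohol
Product: 22 (4R,5S)-4-[(1R,2Z)-1-(tert-butyldimethylsilyloxy)-3-iodobut-2-en-1-yl]-5-[(2R)-2-methyl-2-(triethylsilyloxy)but-3-yn-1-yl]oxolan-2-one
Conditions: TBSOTf, 2,6-lutidine, CH2Cl2, −78 to 0 °C
Reagents that add atoms: tert-butyldimethylsilyl trifluoromethanesulfonate, CC(C)(C)[Si](C)(C)OS(=O)(=O)C(F)(F)F
Why: Prompt silyl triflate protection of the hindered C6 carbinol blocks migration of the lactone from O8 to O6 and, later, capture of the acylpalladium by O6.

**Step 14**
Reactants: 22 bis-silyl ether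
Product: 24 (3S,4R,5S)-4-[(1R,2Z)-1-(tert-butyldimethylsilyloxy)-3-iodobut-2-en-1-yl]-3-[(dimethylamino)methyl]-5-[(2R)-2-methyl-2-(triethylsilyloxy)but-3-yn-1-yl]oxolan-2-one, via silyl ketene acetal 23 (not isolated)
Conditions: TMSOTf, Et3N, CH2Cl2, 0 °C; then dimethyl(methylidene)ammonium iodide, rt; aq. NaHCO3
Reagents that add atoms: trimethylsilyl trifluoromethanesulfonate, C[Si](C)(C)OS(=O)(=O)C(F)(F)F (its silyl group is held only in 23); dimethyl(methylidene)ammonium iodide (Eschenmoser's salt), C=[N+](C)C.[I-]
Why: Soft enolisation to the silyl ketene acetal avoids a strong base that would deprotonate the alkyne or eliminate HI, and the Mannich reaction with Eschenmoser's salt installs C13 directly in its amine-masked form, the iminium ion approaching C11 anti to the C7 side chain (11S, all-trans lactone).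

**Step 15**
Reactants: 24 Mannich base
Product: 25 (3S,4R,5S)-4-[(1R,2Z)-1-(tert-butyldimethylsilyloxy)-3-iodobut-2-en-1-yl]-3-[(dimethylamino)methyl]-5-[(2R)-2-hydroxy-2-methylbut-3-yn-1-yl]oxolan-2-one
Conditions: HF·pyridine, pyridine, THF, 0 °C; aq. NaHCO3
Reagents that add atoms: none
Why: Buffered HF·pyridine distinguishes silyl ethers by size, so the TES ether on O10 should be cleaved while the bulkier TBS ether on O6 stays.

**Step 16**
Reactants: 25 Z vinyl iodide/tertiary propargylic alcohol; 26 carbon monoxide
Product: 27 (6S,7R,8S,10R,11S)-6-(tert-butyldimethylsilyloxy)-13-(dimethylamino)-10-hydroxy-3-oxogermacr-4Z-en-1-yn-12,8-olide (ten-membered 4-hydroxy-2-ynone)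
Conditions: PdCl2(PPh3)2 (10 mol %), CuI (10 mol %), Et3N (10 equiv), CO (1 atm), THF, 35 °C, 25 added by syringe pump over 16 h (final 1 mM)
Reagents that add atoms: none
Why: Proposed new method: zerovalent palladium, formed in the flask from PdCl2(PPh3)2, inserts into the C4–iodine bond with retention of the Z geometry, CO inserts to give the C3 acylpalladium iodide, the copper acetylide of C2 (CuI, Et3N) transmetalates, and reductive elimination forms C2–C3, so C3–C4 and C2–C3 both arise in one catalytic cycle. The closest known reaction types are the intermolecular carbonylative Sonogashira coupling of alkenyl or aryl iodides with tertiary propargylic alcohols and, for ring formation, the carbonylative Stille macrocyclisation of alkenyl electrophiles, whereas a ten-membered ynone closure of this kind is not known. Ring B (C1–C10) closes end to end: transmetalation gives an eleven-membered acyl(alkynyl)palladacycle that contracts on reductive elimination, and the ring should be reachable because ten-membered rings holding a Z alkene and even two alkynes are isolable. No stereocentre is formed, C6, C7, C8, C10 and C11 are spectators, and the C4=C5 geometry is carried over from the iodide. The step needs CO insertion before alkynylation, which the substrate secures because direct coupling would demand a nine-membered Z enyne, and it needs ring closure before oligomerisation, which is served by slow addition at high dilution and by the Z alkene, the trans lactone and the quaternary C10 turning both chain ends toward each other. Side channels are closed by design, since O6 is silylated so the acylpalladium cannot lactonise to a butenolide, C11–C13 is saturated so there is no Heck acceptor, and the tertiary O10–H could only give a nine-membered lactone.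

**Step 17**
Reactants: 27 macrocyclic ynone
Product: 29 (6S,7R,8S,10R,11S)-6-(tert-butyldimethylsilyloxy)-13-(dimethylamino)-3,10-epoxy-1-oxogermacra-2,4Z-dien-12,8-olide, via enaminone 28 (not isolated)
Conditions: Et2NH (5 equiv), THF, rt; then AcOH–H2O, rt
Reagents that add atoms: diethylamine, CCNCC (held only in 28); water, O (its oxygen becomes the C1 ketone oxygen, while the oxygen brought in by CO leaves as water)
Why: This is the known amine-mediated conversion of 4-hydroxy-2-ynones into 3(2H)-furanones: aza-Michael addition at C1, favoured over the hindered enone carbon C5 and helped by release of alkyne strain, gives the E enaminone, and in aqueous acid O10 adds to the C3 carbonyl (5-exo-trig closure of ring C), water is lost and the C1 iminium ion is hydrolysed, C10 keeping its configuration because its C–O bond is never broken.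

**Step 18**
Reactants: 29 furanone silyl ether
Product: 30 (6S,7S,8S,10R,11S)-13-(dimethylamino)-3,10-epoxy-6-hydroxy-1-oxogermacra-2,4Z-dien-12,8-olide
Conditions: HF·pyridine, THF, 0 °C to rt; aq. NaHCO3
Reagents that add atoms: none
Why: Acidic fluoride desilylation frees O6 without the basic conditions that would endanger the furanone or move the lactone.

**Step 19**
Reactants: 30 C6 alcohol; 31 angelic acid
Product: 33 (6S,7R,8S,10R,11S)-6-angeloyloxy-13-(dimethylamino)-3,10-epoxy-1-oxogermacra-2,4Z-dien-12,8-olide, via mixed anhydride 32 (not isolated)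
Conditions: 31, 2,4,6-trichlorobenzoyl chloride, Et3N, toluene, rt; then 30, 75 °C
Reagents that add atoms: 2,4,6-trichlorobenzoyl chloride, O=C(Cl)c1c(Cl)cc(Cl)cc1Cl (held only in 32)
Why: Yamaguchi-type mixed anhydride esterification without a nucleophilic catalyst is the established way to acylate hindered secondary alcohols with angelic acid while keeping the Z geometry, attack taking place at the less shielded angeloyl carbonyl with retention at C6.

**Step 20**
Reactants: 33 angelate amine
Product: 35 target, (6S,7R,8S,10R)-6-angeloyloxy-3,10-epoxy-1-oxogermacra-2,4Z,11(13)-trien-12,8-olide, via trimethylammonium iodide 34 (not isolated)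
Conditions: MeI (10 equiv), CH2Cl2, rt; evaporate; then aq. NaHCO3, CH2Cl2, rt
Reagents that add atoms: iodomethane, CI (held only in 34)
Why: Quaternisation of the only amine followed by a mild Hofmann-type E1cB elimination (C11–H is α to the lactone carbonyl) unmasks the C11=C13 methylene and removes the auxiliary C11 centre without touching C6, C7, C8 or C10.

**Compound list**

1 | (R)-citramalic acid | OC(=O)C[C@@](C)(O)C(=O)O | starting material
2 | 2-[(4R)-2,2,4-trimethyl-5-oxo-1,3-dioxolan-4-yl]acetic acid | OC(=O)C[C@@]1(C)OC(C)(C)OC1=O | intermediate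
3 | (5R)-5-(2-hydroxyethyl)-2,2,5-trimethyl-1,3-dioxolan-4-one | OCC[C@@]1(C)OC(C)(C)OC1=O | intermediate (not isolated)
4 | (3R)-3-hydroxy-3-methyloxolan-2-one | C[C@@]1(O)CCOC1=O | intermediate
5 | (3R)-3-methyl-3-(triethylsilyloxy)oxolan-2-one | C[C@@]1(O[Si](CC)(CC)CC)CCOC1=O | intermediate
6 | (3R)-3-methyl-3-(triethylsilyloxy)oxolan-2-ol, anomer mixture | C[C@@]1(O[Si](CC)(CC)CC)CCOC1O | intermediate
7 | (3R)-3-methyl-3-(triethylsilyloxy)pent-4-yn-1-ol | OCC[C@@](C)(O[Si](CC)(CC)CC)C#C | intermediate
8 | (3R)-3-methyl-3-(triethylsilyloxy)pent-4-ynal | O=CC[C@@](C)(O[Si](CC)(CC)CC)C#C | intermediate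
9 | (4R)-4-benzyl-1,3-oxazolidin-2-one | O=C1N[C@H](Cc2ccccc2)CO1 | starting material
10 | methyl 4-chloro-4-oxobutanoate | COC(=O)CCC(=O)Cl | starting material
11 | methyl 4-[(4R)-4-benzyl-2-oxo-1,3-oxazolidin-3-yl]-4-oxobutanoate | COC(=O)CCC(=O)N1[C@H](Cc2ccccc2)COC1=O | intermediate
12 | Z dibutylboron enolate of 11 | COC(=O)C/C=C(\OB(CCCC)CCCC)N1[C@H](Cc2ccccc2)COC1=O | intermediate (not isolated)
13 | methyl (3R,4S,6R)-3-{[(4R)-4-benzyl-2-oxo-1,3-oxazolidin-3-yl]carbonyl}-4-hydroxy-6-methyl-6-(triethylsilyloxy)oct-7-ynoate | COC(=O)C[C@H]([C@@H](O)C[C@@](C)(O[Si](CC)(CC)CC)C#C)C(=O)N1[C@H](Cc2ccccc2)COC1=O | intermediate (not isolated)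
14 | trans lactone imide (7R,8S,10R) | O=C1O[C@@H](C[C@@](C)(O[Si](CC)(CC)CC)C#C)[C@H](C(=O)N2[C@H](Cc3ccccc3)COC2=O)C1 | intermediate
15 | peroxy acid of 16 | O=C1O[C@@H](C[C@@](C)(O[Si](CC)(CC)CC)C#C)[C@H](C(=O)OO)C1 | intermediate (not isolated)
16 | (2S,3R)-2-[(2R)-2-methyl-2-(triethylsilyloxy)but-3-yn-1-yl]-5-oxooxolane-3-carboxylic acid | O=C1O[C@@H](C[C@@](C)(O[Si](CC)(CC)CC)C#C)[C@H](C(=O)O)C1 | intermediate
17 | tributyl(prop-1-yn-1-yl)stannane | CC#C[Sn](CCCC)(CCCC)CCCC | starting material
18 | acid chloride of 16 | O=C1O[C@@H](C[C@@](C)(O[Si](CC)(CC)CC)C#C)[C@H](C(=O)Cl)C1 | intermediate (not isolated)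
19 | ynone (7R,8S,10R) | O=C1O[C@@H](C[C@@](C)(O[Si](CC)(CC)CC)C#C)[C@H](C(=O)C#CC)C1 | intermediate
20 | Z β-iodoenone (7R,8S,10R) | O=C1O[C@@H](C[C@@](C)(O[Si](CC)(CC)CC)C#C)[C@H](C(=O)/C=C(C)\I)C1 | intermediate
21 | C6 carbinol (6R,7S,8S,10R) | O=C1O[C@@H](C[C@@](C)(O[Si](CC)(CC)CC)C#C)[C@H]([C@@H](O)/C=C(C)\I)C1 | intermediate
22 | C6 TBS ether (6R,7R,8S,10R) | O=C1O[C@@H](C[C@@](C)(O[Si](CC)(CC)CC)C#C)[C@H]([C@@H](O[Si](C)(C)C(C)(C)C)/C=C(C)\I)C1 | intermediate
23 | trimethylsilyl ketene acetal of 22 | C[Si](C)(C)OC1=C[C@@H]([C@@H](O[Si](C)(C)C(C)(C)C)/C=C(C)\I)[C@H](C[C@@](C)(O[Si](CC)(CC)CC)C#C)O1 | intermediate (not isolated)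
24 | Mannich base, O10 TES ether (6R,7R,8S,10R,11S) | O=C1O[C@@H](C[C@@](C)(O[Si](CC)(CC)CC)C#C)[C@H]([C@@H](O[Si](C)(C)C(C)(C)C)/C=C(C)\I)[C@H]1CN(C)C | intermediate
25 | key-step precursor: Z vinyl iodide, C10 propargylic alcohol, amine-masked lactone (6R,7R,8S,10R,11S) | O=C1O[C@@H](C[C@@](C)(O)C#C)[C@H]([C@@H](O[Si](C)(C)C(C)(C)C)/C=C(C)\I)[C@H]1CN(C)C | intermediate
26 | carbon monoxide | [C-]#[O+] | starting material
27 | macrocyclic 4-hydroxy-2-ynone (6S,7R,8S,10R,11S) | O=C1O[C@H]2C[C@@](C)(O)C#CC(=O)/C(C)=C\[C@H](O[Si](C)(C)C(C)(C)C)[C@@H]2[C@H]1CN(C)C | intermediate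
28 | macrocyclic 1-(diethylamino) E enaminone | O=C1O[C@H]2C[C@@](C)(O)/C(N(CC)CC)=C\C(=O)/C(C)=C\[C@H](O[Si](C)(C)C(C)(C)C)[C@@H]2[C@H]1CN(C)C | intermediate (not isolated)
29 | furanone, C6 TBS ether (6S,7R,8S,10R,11S) | O=C1O[C@H]2C[C@@]3(C)OC(=CC3=O)/C(C)=C\[C@H](O[Si](C)(C)C(C)(C)C)[C@@H]2[C@H]1CN(C)C | intermediate
30 | furanone, C6 alcohol (6S,7S,8S,10R,11S) | O=C1O[C@H]2C[C@@]3(C)OC(=CC3=O)/C(C)=C\[C@H](O)[C@@H]2[C@H]1CN(C)C | intermediate
31 | angelic acid, (Z)-2-methylbut-2-enoic acid | C/C=C(/C)C(=O)O | starting material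
32 | angelic 2,4,6-trichlorobenzoic anhydride | C/C=C(/C)C(=O)OC(=O)c1c(Cl)cc(Cl)cc1Cl | intermediate (not isolated)
33 | C6 angelate, amine-masked lactone (6S,7R,8S,10R,11S) | O=C1O[C@H]2C[C@@]3(C)OC(=CC3=O)/C(C)=C\[C@H](OC(=O)/C(C)=C\C)[C@@H]2[C@H]1CN(C)C | intermediate
34 | C13 trimethylammonium iodide of 33 | O=C1O[C@H]2C[C@@]3(C)OC(=CC3=O)/C(C)=C\[C@H](OC(=O)/C(C)=C\C)[C@@H]2[C@H]1C[N+](C)(C)C.[I-] | intermediate (not isolated)
35 | CNP0293168.1 (6S,7R,8S,10R) | C=C1C(=O)O[C@H]2C[C@@]3(C)OC(=CC3=O)/C(C)=C\[C@H](OC(=O)/C(C)=C\C)[C@H]12 | target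

**Step count**

- Total steps: 20.
- Longest linear sequence: 19 steps (steps 1–6 and 8–20, from 1).

**Steps most likely to fail**

**1. Step 16 (labelled step).**
Intermolecular carbonylative coupling to oligomers may outrun ring closure. The acylpalladium may also be intercepted by traces of water or amine before the strained reductive elimination.

The fallback uses known chemistry. It brings C3 in as a hydroxymethyl carbon and closes ring B at C2–C3 by a Nozaki–Hiyama–Kishi reaction. It sets out from 25.
- Stille coupling with (tributylstannyl)methanol (Pd(PPh3)4, toluene, 80 °C) gives the Z allylic alcohol F1.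
- I2 and morpholine in toluene convert the terminal alkyne into the 1-iodoalkyne F2.
- MnO2 in CH2Cl2 oxidises only the primary allylic alcohol, giving the Z enal F3.
- CrCl2 with NiCl2 (cat.) in THF at high dilution closes the ring to the macrocyclic C3 carbinol F4. Its C3 epimers are of no consequence, and iodoalkyne–aldehyde closures of nine- and ten-membered rings are established.
- MnO2 or Dess–Martin periodinane then oxidises C3, and the route is rejoined at 27.

**2. Step 12.**
Facial selectivity may be poor because both flanks of the ketone are sterically demanding. The free C6 carbinol may also draw the lactone over from O8.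

The fallback gives up reagent control and corrects the centre by invertive substitution. It sets out from 20.
- Luche reduction (NaBH4, CeCl3·7H2O, MeOH, −78 °C) gives both carbinols, which are separated.
- The unwanted 6-epimeric carbinol F5 is submitted to a Mitsunobu reaction with 4-nitrobenzoic acid (PPh3, DIAD, toluene, 0 °C). The fully substituted C4 terminus disfavours allylic transposition, and the product is the inverted 4-nitrobenzoate F6.
- K2CO3 in MeOH at 0 °C releases the carbinol, and the route is rejoined at 21.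

**3. Step 19.**
Acylation of the hindered macrocyclic carbinol may be slow. Prolonged heating would then allow isomerisation of the angelate to the tiglate, or migration of the lactone to O6.

The fallback builds the Z alkene on the ester instead of transferring it. It sets out from 30.
- Steglich esterification with 2-[bis(2,2,2-trifluoroethoxy)phosphoryl]propanoic acid (EDC·HCl, 4-(dimethylamino)pyridine, CH2Cl2, rt) gives the phosphonopropionate F7.
- Still–Gennari olefination (KHMDS, 1.0 equiv, 18-crown-6, THF, −78 °C, then acetaldehyde) should form the Z-trisubstituted ester, the phosphonate C–H being by far the most acidic site. The route is rejoined at 33.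

**Further compounds**

F1 | step 16 | Z allylic alcohol (iodine of 25 replaced by CH2OH) | O=C1O[C@@H](C[C@@](C)(O)C#C)[C@H]([C@@H](O[Si](C)(C)C(C)(C)C)/C=C(C)\CO)[C@H]1CN(C)C
F2 | step 16 | 1-iodoalkyne of F1 | O=C1O[C@@H](C[C@@](C)(O)C#CI)[C@H]([C@@H](O[Si](C)(C)C(C)(C)C)/C=C(C)\CO)[C@H]1CN(C)C
F3 | step 16 | Z enal bearing the 1-iodoalkyne | O=C1O[C@@H](C[C@@](C)(O)C#CI)[C@H]([C@@H](O[Si](C)(C)C(C)(C)C)/C=C(C)\C=O)[C@H]1CN(C)C
F4 | step 16 | macrocyclic C3 carbinol (C3 epimers) | O=C1O[C@H]2C[C@@](C)(O)C#CC(O)/C(C)=C\[C@H](O[Si](C)(C)C(C)(C)C)[C@@H]2[C@H]1CN(C)C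
F5 | step 12 | 6-epimeric carbinol (6-epi-21) | O=C1O[C@@H](C[C@@](C)(O[Si](CC)(CC)CC)C#C)[C@H]([C@H](O)/C=C(C)\I)C1
F6 | step 12 | inverted 4-nitrobenzoate of 21 | O=C1O[C@@H](C[C@@](C)(O[Si](CC)(CC)CC)C#C)[C@H]([C@@H](OC(=O)c2ccc(cc2)[N+](=O)[O-])/C=C(C)\I)C1
F7 | step 19 | C6 2-[bis(2,2,2-trifluoroethoxy)phosphoryl]propanoate of 30 | O=C1O[C@H]2C[C@@]3(C)OC(=CC3=O)/C(C)=C\[C@H](OC(=O)C(C)P(=O)(OCC(F)(F)F)OCC(F)(F)F)[C@@H]2[C@H]1CN(C)C
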